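The route rests on cutting the oxirane CH2 (C-3) away from both the quaternary carbon C-2 and the ring oxygen. Because the oxirane is terminal and 2,2-disubstituted (C-2 carries only the benzene ring and the CH2O arm), C-3 can be brought in as the methylene of a sulfoxonium ylide and added to the carbonyl of an aryl ketone. One catalytic, enantioselective methylene transfer thus makes the C-2–C-3 and C-3–O bonds, the three-membered ring and the only stereocentre. The precursor is the 2-silyloxy-1-arylethanone 9; its phenol is an allyl ether (removable under neutral palladium catalysis beside the oxirane) and its formyl carbon a silylated benzylic alcohol.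

Key step: step 8

Assumption: the sense of induction of the binaphthoxide catalyst on ketone 9 is not taken as known; the (R)-ligand is written on the working model that the CH2OSi arm sits where the methyl group of a methyl ketone sits, and the (S)-ligand would be used, with nothing else changed, if the first run shows attack on the other face.

Step 1
Reactants: 1 4-bromo-3-hydroxybenzaldehyde
Product: 2 4-bromo-3-(prop-2-en-1-yloxy)benzaldehyde
Conditions: allyl bromide, K2CO3, DMF, rt
Reagents that add atoms: allyl bromide, C=CCBr
Why: Williamson etherification (SN2 of the phenoxide on allyl bromide); the allyl ether is chosen because it tolerates n-BuLi, the ylide and fluoride, cannot shift to a neighbouring alkoxide as a phenolic silyl group could, and is later removed without acid beside the oxirane.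

Step 2
Reactants: 2 4-bromo-3-(prop-2-en-1-yloxy)benzaldehyde
Product: 3 [4-bromo-3-(prop-2-en-1-yloxy)phenyl]methanol
Conditions: NaBH4, MeOH, 0 °C
Reagents that add atoms: none
Why: Borohydride reduction of the aryl aldehyde, which leaves the aryl bromide and the allyl ether alone and stores the formyl carbon at the alcohol level, out of reach of n-BuLi and of the ylide.

Step 3
Reactants: 3 [4-bromo-3-(prop-2-en-1-yloxy)phenyl]methanol
Product: 4 {[4-bromo-3-(prop-2-en-1-yloxy)phenyl]methoxy}(tert-butyl)dimethylsilane
Conditions: TBSCl, imidazole, CH2Cl2, rt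
Reagents that add atoms: tert-butyldimethylsilyl chloride, CC(C)(C)[Si](C)(C)Cl
Why: Imidazole-promoted silylation of an unhindered primary alcohol through the N-silylimidazolium ion.

Step 4
Reactants: 5 methyl glycolate
Product: 6 methyl 2-[(tert-butyldimethylsilyl)oxy]acetate
Conditions: TBSCl, imidazole, CH2Cl2, rt
Reagents that add atoms: tert-butyldimethylsilyl chloride, CC(C)(C)[Si](C)(C)Cl
Why: The same imidazole-promoted silylation, applied to the primary hydroxyl of the glycolate.

Step 5
Reactants: 6 methyl 2-[(tert-butyldimethylsilyl)oxy]acetate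
Product: 7 2-[(tert-butyldimethylsilyl)oxy]-N-methoxy-N-methylacetamide
Conditions: MeNH(OMe)·HCl, iPrMgCl, THF, −20 to 0 °C
Reagents that add atoms: N,O-dimethylhydroxylamine hydrochloride, CNOC.Cl
Why: Weinreb amide synthesis by aminolysis of the ester with the chloromagnesium amide made in the flask; the chelated adduct resists further attack by the Grignard reagent.

Step 6
Reactants: 4 {[4-bromo-3-(prop-2-en-1-yloxy)phenyl]methoxy}(tert-butyl)dimethylsilane; 7 2-[(tert-butyldimethylsilyl)oxy]-N-methoxy-N-methylacetamide
Product: 9 2-[(tert-butyldimethylsilyl)oxy]-1-[4-({[tert-butyldimethylsilyl]oxy}methyl)-2-(prop-2-en-1-yloxy)phenyl]ethan-1-one, via aryllithium 8 (not isolated)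
Conditions: n-BuLi, THF, −78 °C; then 7, −78 to −20 °C; aq. NH4Cl
Reagents that add atoms: none
Why: Bromine–lithium exchange at −78 °C outruns deprotonation, and aryllithium 8 acylates the amide through a five-membered lithium chelate that collapses to the ketone only on work-up (Weinreb ketone synthesis), so no tertiary alcohol should form.

Step 7
Reactants: 10 trimethylsulfoxonium iodide
Product: 11 dimethyloxosulfonium methylide (THF solution, used as such)
Conditions: NaH, THF, reflux; filtered under argon, titrated
Reagents that add atoms: none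
Why: Deprotonation of the sulfoxonium salt by NaH gives the stabilised Corey–Chaykovsky ylide, and filtration removes the salts before the catalytic step.

Step 8
Reactants: 9 2-[(tert-butyldimethylsilyl)oxy]-1-[4-({[tert-butyldimethylsilyl]oxy}methyl)-2-(prop-2-en-1-yloxy)phenyl]ethan-1-one; 11 dimethyloxosulfonium methylide
Product: 13 tert-butyl{[(2R)-2-[4-({[tert-butyldimethylsilyl]oxy}methyl)-2-(prop-2-en-1-yloxy)phenyl]oxiran-2-yl]methoxy}dimethylsilane, via sulfoxonium betaine 12 (not isolated)
Conditions: 11 (1.2 equiv, slow addition), LaLi3[(R)-binaphthoxide]3 (5 mol %, trivalent lanthanum), (2,4,6-(MeO)3C6H2)3P=O (5 mol %), 5 Å MS, THF, rt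
Reagents that add atoms: none
Why: Catalytic asymmetric Corey–Chaykovsky epoxidation: the lanthanum–lithium binaphthoxide, its pocket tightened by the bound phosphine oxide, activates the ketone carbonyl as a Lewis acid and holds the ylide through its sulfoxonium oxygen, so the ylide carbon adds to one enantiotopic face of C=O and gives betaine 12 with the new C-2–C-3 bond. The alkoxide of 12 then displaces dimethyl sulfoxide from C-3 in a 3-exo-tet closure that forms the C-3–O bond and the oxirane, the only ring made. The closest known reaction type is this same catalysed methylene transfer to aryl and alkyl methyl ketones; ketone 9 carries CH2OSi in place of CH3, so the level of facial discrimination is the open point of the route. The quaternary stereocentre C-2 is set under catalyst control by the chirality of the binaphthoxide ligands, since 9 has no stereocentre of its own. The step needs enantiofacial selectivity and chemoselectivity for one carbonyl: the size gap between the ortho-allyloxy aryl ring, twisted out of the carbonyl plane, and the slim CH2 of the silyloxymethyl arm should let the pocket tell the faces apart, the weakly basic silyl ether oxygens should not chelate lanthanum, and 9 offers the ylide no other electrophile. Deprotonation of 9 at its α-CH2 by the ylide would merely regenerate both partners.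

Step 9
Reactants: 13 tert-butyl{[(2R)-2-[4-({[tert-butyldimethylsilyl]oxy}methyl)-2-(prop-2-en-1-yloxy)phenyl]oxiran-2-yl]methoxy}dimethylsilane
Product: 14 [(2S)-2-[4-(hydroxymethyl)-2-(prop-2-en-1-yloxy)phenyl]oxiran-2-yl]methanol
Conditions: Bu4NF, THF, 0 °C to rt
Reagents that add atoms: none
Why: Fluoride-driven cleavage of both Si–O bonds; the allyl ether is inert, and the alkoxide next to the oxirane can at most undergo a Payne shift that is degenerate here and returns the same enantiomer (the descriptor changes from R to S only through the CIP ranking).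

Step 10
Reactants: 14 [(2S)-2-[4-(hydroxymethyl)-2-(prop-2-en-1-yloxy)phenyl]oxiran-2-yl]methanol
Product: 15 4-[(2S)-2-(hydroxymethyl)oxiran-2-yl]-3-(prop-2-en-1-yloxy)benzaldehyde
Conditions: MnO2 (activated, excess), CH2Cl2, rt
Reagents that add atoms: none
Why: MnO2 oxidises benzylic alcohols selectively, so the unactivated primary alcohol on the oxirane should stay, and the neutral medium does not endanger the oxirane while the phenol is still masked.

Step 11
Reactants: 15 4-[(2S)-2-(hydroxymethyl)oxiran-2-yl]-3-(prop-2-en-1-yloxy)benzaldehyde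
Product: 17 [(2R)-2-[4-formyl-2-(3-methylbutanoyloxy)phenyl]oxiran-2-yl]methyl 3-methylbutanoate (CNP0274578.1), via free phenol 16 (not isolated)
Conditions: Pd(PPh3)4 (5 mol %), morpholine (1.5 equiv), THF, 0 °C to rt; then Et3N, DMAP (cat.), (iPrCH2CO)2O, 0 °C
Reagents that add atoms: 3-methylbutanoic anhydride, CC(C)CC(=O)OC(=O)CC(C)C
Why: Tsuji–Trost deallylation (zerovalent palladium ionises the aryl allyl ether and morpholine traps the π-allyl group) followed in the same flask by DMAP-catalysed acylation of phenol and primary alcohol, so the free phenol ortho to the oxirane exists only briefly and C-2 is never touched.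

Compound list
1 | 4-bromo-3-hydroxybenzaldehyde | O=Cc1ccc(Br)c(O)c1 | starting material
2 | 4-bromo-3-(prop-2-en-1-yloxy)benzaldehyde | O=Cc1ccc(Br)c(OCC=C)c1 | intermediate
3 | [4-bromo-3-(prop-2-en-1-yloxy)phenyl]methanol | OCc1ccc(Br)c(OCC=C)c1 | intermediate
4 | {[4-bromo-3-(prop-2-en-1-yloxy)phenyl]methoxy}(tert-butyl)dimethylsilane | CC(C)(C)[Si](C)(C)OCc1ccc(Br)c(OCC=C)c1 | intermediate
5 | methyl glycolate | COC(=O)CO | starting material
6 | methyl 2-[(tert-butyldimethylsilyl)oxy]acetate | COC(=O)CO[Si](C)(C)C(C)(C)C | intermediate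
7 | 2-[(tert-butyldimethylsilyl)oxy]-N-methoxy-N-methylacetamide | CON(C)C(=O)CO[Si](C)(C)C(C)(C)C | intermediate
8 | [4-({[tert-butyldimethylsilyl]oxy}methyl)-2-(prop-2-en-1-yloxy)phenyl]lithium | [Li]c1ccc(CO[Si](C)(C)C(C)(C)C)cc1OCC=C | intermediate (not isolated)
9 | 2-[(tert-butyldimethylsilyl)oxy]-1-[4-({[tert-butyldimethylsilyl]oxy}methyl)-2-(prop-2-en-1-yloxy)phenyl]ethan-1-one | CC(C)(C)[Si](C)(C)OCC(=O)c1ccc(CO[Si](C)(C)C(C)(C)C)cc1OCC=C | intermediate
10 | trimethylsulfoxonium iodide | C[S+](C)(C)=O.[I-] | starting material
11 | dimethyloxosulfonium methylide | [CH2-][S+](C)(C)=O | intermediate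
12 | (2S)-1-[(tert-butyldimethylsilyl)oxy]-2-[4-({[tert-butyldimethylsilyl]oxy}methyl)-2-(prop-2-en-1-yloxy)phenyl]-3-(dimethyloxosulfonio)propan-2-olate (betaine) | CC(C)(C)[Si](C)(C)OC[C@@]([O-])(c1ccc(CO[Si](C)(C)C(C)(C)C)cc1OCC=C)C[S+](C)(C)=O | intermediate (not isolated)
13 | tert-butyl{[(2R)-2-[4-({[tert-butyldimethylsilyl]oxy}methyl)-2-(prop-2-en-1-yloxy)phenyl]oxiran-2-yl]methoxy}dimethylsilane | CC(C)(C)[Si](C)(C)OC[C@@]1(c2ccc(CO[Si](C)(C)C(C)(C)C)cc2OCC=C)CO1 | intermediate
14 | [(2S)-2-[4-(hydroxymethyl)-2-(prop-2-en-1-yloxy)phenyl]oxiran-2-yl]methanol | OC[C@@]1(c2ccc(CO)cc2OCC=C)CO1 | intermediate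
15 | 4-[(2S)-2-(hydroxymethyl)oxiran-2-yl]-3-(prop-2-en-1-yloxy)benzaldehyde | OC[C@@]1(c2ccc(C=O)cc2OCC=C)CO1 | intermediate
16 | 3-hydroxy-4-[(2S)-2-(hydroxymethyl)oxiran-2-yl]benzaldehyde | OC[C@@]1(c2ccc(C=O)cc2O)CO1 | intermediate (not isolated)
17 | [(2R)-2-[4-formyl-2-(3-methylbutanoyloxy)phenyl]oxiran-2-yl]methyl 3-methylbutanoate | CC(C)CC(=O)OC[C@@]1(c2ccc(C=O)cc2OC(=O)CC(C)C)CO1 | target

Total step count: 11 (two of them make amide 7, one makes ylide 11).
Longest linear sequence: 8 steps (steps 1, 2, 3, 6, 8, 9, 10, 11).

Steps most likely to fail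

Step 8. The catalyst may discriminate poorly between the carbonyl faces when the small arm is CH2OSi instead of CH3, or turnover may stall if the oxygen-rich substrate ties up the lanthanum. The fallback uses known chemistry, sets out from ketone 9 and comes back at diol 14. Wittig methylenation of 9 (Ph3PCH3Br, KOtBu, THF) should give tert-butyl({2-[4-({[tert-butyldimethylsilyl]oxy}methyl)-2-(prop-2-en-1-yloxy)phenyl]prop-2-en-1-yl}oxy)dimethylsilane F1. Bu4NF should then free 2-[4-(hydroxymethyl)-2-(prop-2-en-1-yloxy)phenyl]prop-2-en-1-ol F2. Katsuki–Sharpless epoxidation of F2 (Ti(OiPr)4, L-(+)-diethyl tartrate, tBuOOH, 4 Å MS, CH2Cl2, −20 °C) is directed by the allylic hydroxyl, so the allyl ether alkene is left alone. L-(+)-tartrate is proposed on the empirical face rule by which this antipode gives (2S)-epoxy alcohols from simple primary allylic alcohols such as (E)-hex-2-en-1-ol. The aryl ring takes the place of the C-2 hydrogen and also ranks lowest, so the same face corresponds to (S)-14. The stereocentre is then set by the tartrate.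

Step 11. The phenoxide freed ortho to the oxirane may attack the oxirane CH2 (closure to a dihydrobenzofuranol) or push the ring open before it is acylated. The fallback sets out from 15 and comes back at target 17. The primary alcohol is acylated first (3-methylbutanoic anhydride, Et3N, DMAP) to [(2R)-2-[4-formyl-2-(prop-2-en-1-yloxy)phenyl]oxiran-2-yl]methyl 3-methylbutanoate F3. Palladium-catalysed hydrostannolysis of the allyl ether (PdCl2(PPh3)2 cat., Bu3SnH, CH2Cl2, rt) then releases the phenol oxygen as the covalent, non-basic [(2R)-2-{4-formyl-2-[(tributylstannyl)oxy]phenyl}oxiran-2-yl]methyl 3-methylbutanoate F4 (not isolated). 3-Methylbutanoyl chloride, added to the same flask once the hydride is consumed, converts O–Sn into the aryl ester, so a free phenoxide never forms.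

Step 6. The aryllithium may be quenched by proton transfer from the α-CH2 of amide 7 or from the allylic OCH2 instead of adding to the amide. The fallback sets out from bromide 4 and comes back at ketone 9. Magnesium insertion (Mg, LiCl, THF) should give the less basic bromo[4-({[tert-butyldimethylsilyl]oxy}methyl)-2-(prop-2-en-1-yloxy)phenyl]magnesium F5. Addition to (tert-butyldimethylsilyloxy)acetaldehyde at −40 °C should give racemic 2-[(tert-butyldimethylsilyl)oxy]-1-[4-({[tert-butyldimethylsilyl]oxy}methyl)-2-(prop-2-en-1-yloxy)phenyl]ethan-1-ol F6. Dess–Martin oxidation (NaHCO3, CH2Cl2) removes that stereocentre and delivers 9.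

Further compounds
F1 | step 8 | tert-butyl({2-[4-({[tert-butyldimethylsilyl]oxy}methyl)-2-(prop-2-en-1-yloxy)phenyl]prop-2-en-1-yl}oxy)dimethylsilane | C=C(CO[Si](C)(C)C(C)(C)C)c1ccc(CO[Si](C)(C)C(C)(C)C)cc1OCC=C
F2 | step 8 | 2-[4-(hydroxymethyl)-2-(prop-2-en-1-yloxy)phenyl]prop-2-en-1-ol | C=C(CO)c1ccc(CO)cc1OCC=C
F3 | step 11 | [(2R)-2-[4-formyl-2-(prop-2-en-1-yloxy)phenyl]oxiran-2-yl]methyl 3-methylbutanoate | CC(C)CC(=O)OC[C@@]1(c2ccc(C=O)cc2OCC=C)CO1
F4 | step 11 | [(2R)-2-{4-formyl-2-[(tributylstannyl)oxy]phenyl}oxiran-2-yl]methyl 3-methylbutanoate | CC(C)CC(=O)OC[C@@]1(c2ccc(C=O)cc2O[Sn](CCCC)(CCCC)CCCC)CO1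
F5 | step 6 | bromo[4-({[tert-butyldimethylsilyl]oxy}methyl)-2-(prop-2-en-1-yloxy)phenyl]magnesium | Br[Mg]c1ccc(CO[Si](C)(C)C(C)(C)C)cc1OCC=C
F6 | step 6 | 2-[(tert-butyldimethylsilyl)oxy]-1-[4-({[tert-butyldimethylsilyl]oxy}methyl)-2-(prop-2-en-1-yloxy)phenyl]ethan-1-ol (racemic) | CC(C)(C)[Si](C)(C)OCC(O)c1ccc(CO[Si](C)(C)C(C)(C)C)cc1OCC=C
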